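**Retrosynthetic overview**
1. β‑Tocopherol ⇐ reductive C–S cleavage of a 2‑(p‑tolylsulfinylmethyl)chroman; the CH2–S carbon becomes the C2 methyl.
2. Dihydropyran ring (the only ring built; the benzene ring is bought) ⇐ 6‑exo intramolecular oxa‑Michael addition of the hydroquinone OH onto an enantiopure β,β‑dialkyl vinyl sulfoxide, which sets C2.
3. Vinyl sulfoxide ⇐ syn‑carbocupration joining a 2‑arylethylcopper reagent and a C18 alkynyl sulfoxide (the convergent union).
4. Arylethyl bromide ⇐ 2,5‑dimethylhydroquinone (MOM protection, ortho‑lithiation, ethylene oxide). Alkynyl sulfoxide ⇐ natural phytol (ozonolysis, ketone→alkyne, Andersen sulfinylation); 4'R and 8'R come from phytol unchanged.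

Assumption: natural (2E,7R,11R)‑phytol is bought as the single isomer. Only materials that supply skeleton or the sulfinyl auxiliary are numbered; simple reagents are given by name and SMILES within each step.

---

**Step 1**
Reactants: 1, 2,5‑dimethylhydroquinone
Product: 2, 1,4‑bis(methoxymethoxy)‑2,5‑dimethylbenzene
Conditions: NaH, MOMCl, DMF, 0 °C→rt, N2
Reagents that add atoms: chloromethyl methyl ether (MOMCl), COCCl
Why: Williamson O‑alkylation of both phenoxides gives the bis‑MOM ether, which blocks hydroquinone oxidation and provides the directing group for step 2.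

**Step 2**
Reactants: 2; 3, ethylene oxide
Product: 4, 2‑[2,5‑bis(methoxymethoxy)‑3,6‑dimethylphenyl]ethan‑1‑ol
Conditions: n‑BuLi (1.1 equiv), TMEDA, Et2O, 0 °C→rt; then ethylene oxide, −78 °C→rt
Reagents that add atoms: none beyond 3
Why: OMOM‑directed ortho‑metalation at one of the two equivalent ring C–H positions, then epoxide opening by the aryllithium, installs the two carbons that become C4 and C3.

**Step 3**
Reactants: 4
Product: 5, 3‑(2‑bromoethyl)‑1,4‑bis(methoxymethoxy)‑2,5‑dimethylbenzene
Conditions: CBr4, PPh3, 2,6‑lutidine, CH2Cl2, 0 °C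
Reagents that add atoms: carbon tetrabromide, BrC(Br)(Br)Br
Why: Appel bromination of the primary alcohol under buffered conditions that leave the MOM ethers intact.

**Step 4**
Reactants: 6, natural phytol, (2E,7R,11R)‑3,7,11,15‑tetramethylhexadec‑2‑en‑1‑ol
Product: 7, (6R,10R)‑6,10,14‑trimethylpentadecan‑2‑one
Conditions: O3, CH2Cl2/MeOH, −78 °C; Me2S, →rt
Reagents that add atoms: ozone, [O-][O+]=O
Why: Ozonolysis with reductive work‑up cleaves the only alkene to the methyl ketone; both stereocentres are remote and non‑epimerisable.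

**Step 5**
Reactants: 7
Product: 8, (6R,10R)‑6,10,14‑trimethylpentadec‑1‑yne
Conditions: LDA (1.1 equiv), THF, −78 °C; ClP(O)(OEt)2, →rt; then LDA (2.3 equiv), −78 °C→rt
Reagents that add atoms: none
Why: Kinetic enolisation on the methyl side, enol phosphate formation and double‑base elimination (Negishi methyl ketone→terminal alkyne) give the alkyne; any internal isomer cannot react in step 7 and is removed there.

**Step 6**
Reactants: 9, sodium p‑toluenesulfinate; 10, menthol, as the enantiomer that leads to the crystalline (S)‑sulfinate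
Product: 11, menthyl (S)‑p‑toluenesulfinate
Conditions: SOCl2, toluene, 0 °C→rt; then 10, Et3N, Et2O, 0 °C; crystallise from acetone with cat. conc. HCl, −20 °C
Reagents that add atoms: none beyond 9 and 10
Why: Esterification of the sulfinyl chloride gives both sulfur epimers, and HCl‑mediated epimerisation with selective crystallisation funnels them to the (S)‑sulfinate (Andersen reagent).

**Step 7**
Reactants: 8; 11
Product: 12, (S)‑p‑tolyl (6R,10R)‑6,10,14‑trimethylpentadec‑1‑ynyl sulfoxide
Conditions: EtMgBr, THF, 0→40 °C; then add to 11, toluene, −20 °C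
Reagents that add atoms: none beyond 11
Why: Andersen sulfoxide synthesis, in which the alkynyl Grignard displaces mentholate at sulfur with clean inversion; the descriptor is S because alkynyl outranks tolyl.

**Step 8**
Reactants: 5; 12
Product: 13, (R at sulfur, E)‑vinyl sulfoxide: p‑tolyl‑S(O)–CH=C(CH2CH2Ar)(C16 chain), with ArCH2CH2 trans to S and the (4R,8R)‑4,8,12‑trimethyltridecyl chain cis to S (Ar = 2,5‑bis(methoxymethoxy)‑3,6‑dimethylphenyl)
Conditions: 5, Mg, THF, rt; CuBr·SMe2 (1 equiv), −40 °C; add 12, −78 °C, 2 h; aq NH4Cl/NH3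
Reagents that add atoms: none
Why: Stereospecific syn‑carbocupration by the monoalkylcopper reagent puts the new alkyl group β and trans to sulfur (copper α, then protonated with retention), so a single alkene isomer forms and sulfur is untouched (now R because tolyl outranks vinyl).

**Step 9**
Reactants: 13
Product: 14, the corresponding free hydroquinone: (R at sulfur, E)‑3‑[3‑(p‑tolylsulfinylmethylidene)‑(7R,11R)‑7,11,15‑trimethylhexadecyl]‑2,5‑dimethylbenzene‑1,4‑diol
Conditions: TsOH·H2O, degassed MeOH, 50 °C, Ar
Reagents that add atoms: none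
Why: Acid‑catalysed acetal exchange removes both MOM groups; a halide‑free acid avoids racemisation of the sulfoxide, and the deactivated vinyl sulfoxide is inert to it.

**Step 10 (key ring closure)**
Reactants: 14
Product: 15, (2R)‑5,8‑dimethyl‑2‑{[(R)‑p‑tolylsulfinyl]methyl}‑2‑[(4R,8R)‑4,8,12‑trimethyltridecyl]chroman‑6‑ol
Conditions: NaOMe (2.5 equiv), degassed MeOH/THF, rt→40 °C, Ar; aq NH4Cl
Reagents that add atoms: none
Why: Intramolecular 6‑exo oxa‑Michael addition of the ortho phenoxide to the vinyl sulfoxide, with MeOH protonating the α‑sulfinyl carbanion; A(1,3) strain from the cis β‑chain puts the sulfur lone pair in the alkene plane and oxygen attacks the face anti to p‑tolyl, which for the (R at sulfur, E) isomer gives 2R.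

**Step 11**
Reactants: 15
Product: 16, β‑tocopherol, (2R)‑2,5,8‑trimethyl‑2‑[(4R,8R)‑4,8,12‑trimethyltridecyl]chroman‑6‑ol
Conditions: Raney Ni (W‑2, excess), EtOH, 50 °C, under N2/H2
Reagents that add atoms: none
Why: Reductive desulfurisation cleaves the C–S bond so the CH2S(O)Tol group becomes the C2 methyl; no bond to C2 is broken, so 2R is retained.

---

**Compound list**
1 | 2,5‑dimethylhydroquinone | Cc1cc(O)c(C)cc1O | starting material
2 | 1,4‑bis(methoxymethoxy)‑2,5‑dimethylbenzene | COCOc1cc(C)c(OCOC)cc1C | intermediate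
3 | ethylene oxide | C1CO1 | starting material
4 | 2‑[2,5‑bis(methoxymethoxy)‑3,6‑dimethylphenyl]ethan‑1‑ol | COCOc1c(C)cc(OCOC)c(C)c1CCO | intermediate
5 | 3‑(2‑bromoethyl)‑1,4‑bis(methoxymethoxy)‑2,5‑dimethylbenzene | COCOc1c(C)cc(OCOC)c(C)c1CCBr | intermediate
6 | (2E,7R,11R)‑phytol | C/C(CCC[C@H](C)CCC[C@H](C)CCCC(C)C)=C\CO | starting material
7 | (6R,10R)‑6,10,14‑trimethylpentadecan‑2‑one | CC(=O)CCC[C@H](C)CCC[C@H](C)CCCC(C)C | intermediate
8 | (6R,10R)‑6,10,14‑trimethylpentadec‑1‑yne | C#CCCC[C@H](C)CCC[C@H](C)CCCC(C)C | intermediate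
9 | sodium p‑toluenesulfinate | Cc1ccc(cc1)S(=O)[O-].[Na+] | starting material
10 | menthol (one enantiomer; its configuration is not encoded in the SMILES of 10 or 11) | CC(C)C1CCC(C)CC1O | starting material
11 | menthyl (S)‑p‑toluenesulfinate | Cc1ccc(cc1)[S@@](=O)OC1CC(C)CCC1C(C)C | intermediate
12 | (S)‑p‑tolyl (6R,10R)‑6,10,14‑trimethylpentadec‑1‑ynyl sulfoxide | Cc1ccc(cc1)[S@](=O)C#CCCC[C@H](C)CCC[C@H](C)CCCC(C)C | intermediate
13 | (R at S, E)‑bis‑MOM vinyl sulfoxide | Cc1ccc(cc1)[S@](=O)/C=C(\CCC[C@H](C)CCC[C@H](C)CCCC(C)C)/CCc1c(C)c(OCOC)cc(C)c1OCOC | intermediate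
14 | (R at S, E)‑hydroquinone vinyl sulfoxide | Cc1ccc(cc1)[S@](=O)/C=C(\CCC[C@H](C)CCC[C@H](C)CCCC(C)C)/CCc1c(C)c(O)cc(C)c1O | intermediate
15 | (2R)‑2‑{[(R)‑p‑tolylsulfinyl]methyl}chroman‑6‑ol | Cc1cc(O)c(C)c2c1O[C@](C[S@@](=O)c3ccc(C)cc3)(CCC[C@H](C)CCC[C@H](C)CCCC(C)C)CC2 | intermediate
16 | (2R,4'R,8'R)‑β‑tocopherol | Cc1cc(O)c(C)c2c1O[C@](C)(CCC[C@H](C)CCC[C@H](C)CCCC(C)C)CC2 | target

---

**Total step count:** 11
**Longest linear sequence:** 7 (steps 1–3, then 8–11; equally steps 4, 5, 7, then 8–11)

**Three steps most likely to fail, with fallbacks**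
1. **Step 10 (oxa‑Michael).** A β,β‑dialkyl vinyl sulfoxide is a weak acceptor, base may deconjugate it to the allyl sulfoxide, and the 2R outcome is predicted from a conformational model, not from a direct precedent on this substrate. Fallback: change to catalyst control. Make the salicylaldehyde by ortho‑formylation of mono‑protected 1 and combine it with (E)‑phytenal (MnO2 on 6) under a diarylprolinol silyl ether catalyst. This iminium‑mediated vinylogous aldol/intramolecular oxa‑Michael domino closes the chroman, after which the extra carbon is removed by decarbonylation and the benzylic oxygen by ionic reduction.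
2. **Step 8 (carbocupration).** Wurtz coupling may occur during Grignard formation, or residual Grignard may attack sulfur and displace the alkynyl group. Fallback: build the same alkene by carbonyl olefination. Alkylate the terminal aza‑enolate of the N,N‑dimethylhydrazone of 7 with the benzylic bromide ArCH2Br to give ArCH2CH2C(O)R, then run a Horner–Wittig reaction with enantiopure diethyl (p‑tolylsulfinyl)methylphosphonate and separate the E/Z isomers by chromatography.
3. **Step 5 (ketone → terminal alkyne).** Enolisation may not be fully regioselective, giving internal alkyne or allene. Fallback: shorten and re‑extend the chain. Baeyer–Villiger oxidation of 7, acetate hydrolysis to (4R,8R)‑4,8,12‑trimethyltridecan‑1‑ol, conversion to the iodide and alkylation of lithium acetylide–ethylenediamine gives 8 with no regiochemical ambiguity.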